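The route rests on cutting the C6–C7 single bond (prostanoid numbering) that links the exocyclic C7=C8 alkene of the cyclopentenone ring to the C5=C6 alkene of the ester chain. One Negishi coupling, fed by in-flask hydrozirconation of methyl hex-5-ynoate, forms this bond, fixes 5E, carries 7Z and, after acidic work-up, delivers the target. Its precursor is the (Z)-enol triflate of a 5-formyl-2-chlorocyclopentenone. The step exploits the 1,3-relation between ring ketone C9 and exocyclic C7: C7 enters as a formyl carbon that a lithium chelate, then an O-chelated alkenylpalladium, hold cis to C9=O. C12 is set by 1,4-chirality transfer from (R)-4-silyloxycyclopentenone.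

Key step: step 9

Remark: target atoms are numbered as in prostanoids (C1 ester carbon, C8–C12 ring, C13–C20 octenyl chain); η5-cyclopentadienyl ligands are written as σ-bonded C5H5 groups in SMILES.

Step 1
Reactants: 1 (Z)-oct-2-en-1-ol
Product: 2 (Z)-1-chlorooct-2-ene
Conditions: PPh3, CCl4, reflux
Reagents that add atoms: carbon tetrachloride ClC(Cl)(Cl)Cl
Why: Appel reaction; chloride displaces the alkoxyphosphonium group by SN2 at the primary allylic carbon, so neither allylic transposition nor loss of the Z geometry is expected.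

Step 2
Reactants: 2 (Z)-1-chlorooct-2-ene; 3 (R)-4-[(tert-butyldimethylsilyl)oxy]cyclopent-2-en-1-one
Product: 5 (1S,4R)-4-[(tert-butyldimethylsilyl)oxy]-1-[(2Z)-oct-2-en-1-yl]cyclopent-2-en-1-ol, via (Z)-oct-2-enylbarium chloride 4 (not isolated)
Conditions: activated Ba (from BaI2, Li biphenylide), THF, −78 °C; then 3, −78 °C; aq. NH4Cl
Reagents that add atoms: none
Why: α-selective allylbarium 1,2-addition; the allylbarium keeps its Z geometry at −78 °C, reacts at its α-carbon and at C=O faster than it enolises the ketone, and attacks the face anti to the C4 silyloxy group, which sets the tertiary carbinol (the future 12R centre); the minor diastereomer can be removed at this stage.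

Step 3
Reactants: 5 (1S,4R)-4-[(tert-butyldimethylsilyl)oxy]-1-[(2Z)-oct-2-en-1-yl]cyclopent-2-en-1-ol
Product: 6 (1S,4R)-1-[(2Z)-oct-2-en-1-yl]cyclopent-2-ene-1,4-diol
Conditions: TBAF, THF, 0 °C
Reagents that add atoms: none
Why: fluoride-mediated desilylation under non-acidic conditions, so the ionisable tertiary allylic alcohol should survive.

Step 4
Reactants: 6 (1S,4R)-1-[(2Z)-oct-2-en-1-yl]cyclopent-2-ene-1,4-diol
Product: 7 (4S)-4-hydroxy-4-[(2Z)-oct-2-en-1-yl]cyclopent-2-en-1-one
Conditions: MnO2, CH2Cl2, rt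
Reagents that add atoms: none
Why: chemoselective allylic oxidation with MnO2; only the secondary allylic alcohol can be oxidised, the directing stereocentre is spent and the tertiary carbinol remains as the sole stereocentre (1,4-chirality transfer).

Step 5
Reactants: 7 (4S)-4-hydroxy-4-[(2Z)-oct-2-en-1-yl]cyclopent-2-en-1-one
Product: 8 (1S,4S,5R)-4-hydroxy-4-[(2Z)-oct-2-en-1-yl]-6-oxabicyclo[3.1.0]hexan-2-one
Conditions: 30% H2O2, cat. NaOH, MeOH, −20 to 0 °C
Reagents that add atoms: hydrogen peroxide OO
Why: Weitz–Scheffer nucleophilic epoxidation attacks only the electron-poor enone and leaves the isolated Z-alkene; hydroperoxide should add anti to the octenyl group (cis to OH), and both new centres are erased in step 6.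

Step 6
Reactants: 8 (1S,4S,5R)-4-hydroxy-4-[(2Z)-oct-2-en-1-yl]-6-oxabicyclo[3.1.0]hexan-2-one
Product: 9 (4S)-2-chloro-4-hydroxy-4-[(2Z)-oct-2-en-1-yl]cyclopent-2-en-1-one
Conditions: conc. HCl, THF, 0 °C to rt
Reagents that add atoms: hydrogen chloride Cl
Why: acid-promoted epoxide opening by chloride at the carbon α to the ketone (the β-carbon is shielded by the adjacent quaternary centre), followed by dehydration of the α-chloro-β-hydroxy ketone to the 2-chloroenone.

Step 7
Reactants: 9 (4S)-2-chloro-4-hydroxy-4-[(2Z)-oct-2-en-1-yl]cyclopent-2-en-1-one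
Product: 10 (4S)-2-chloro-4-[(2Z)-oct-2-en-1-yl]-4-[(trimethylsilyl)oxy]cyclopent-2-en-1-one
Conditions: TMSCl, imidazole, DMF, 0 °C to rt
Reagents that add atoms: chlorotrimethylsilane C[Si](C)(C)Cl
Why: silyl ether formation on the hindered tertiary alcohol, so that step 8 generates a single enolate and no alkoxide.

Step 8
Reactants: 10 (4S)-2-chloro-4-[(2Z)-oct-2-en-1-yl]-4-[(trimethylsilyl)oxy]cyclopent-2-en-1-one
Product: 13 (Z)-[(2R)-4-chloro-2-[(2Z)-oct-2-en-1-yl]-5-oxo-2-[(trimethylsilyl)oxy]cyclopent-3-en-1-ylidene]methyl trifluoromethanesulfonate, via ketone lithium enolate 11 (not isolated), via formyl-ketone lithium enolate 12 (not isolated)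
Conditions: LiHMDS, THF, −78 °C; HCO2CH2CF3, −78 °C; PhNTf2, −78 to 0 °C
Reagents that add atoms: 2,2,2-trifluoroethyl formate O=COCC(F)(F)F; N-phenylbis(trifluoromethanesulfonimide) O=S(=O)(N(c1ccccc1)S(=O)(=O)C(F)(F)F)C(F)(F)F
Why: Claisen-type C-formylation of the only possible enolate (C5–H2) and O-triflation of the resulting β-keto-aldehyde enolate; lithium chelation between the ring ketone oxygen and the formyl oxygen should hold the new C–O bond cis to C=O and so give the (Z)-enol triflate, while −78 °C suppresses β-elimination of the silyloxy group.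

Step 9
Reactants: 13 (Z)-enol triflate; 14 methyl hex-5-ynoate
Product: 18 chlorovulone III, via alkenylzirconocene chloride 15 (not isolated), via alkenylzinc chloride 16 (not isolated), via chlorovulone III trimethylsilyl ether 17 (not isolated)
Conditions: 14 (slight excess), Cp2Zr(H)Cl, THF, rt; ZnCl2, 0 °C; 13, Pd(PPh3)4 (5 mol%), 0 °C to rt; then aq. citric acid, MeOH, rt
Reagents that add atoms: none
Why: syn-hydrozirconation of 14 places zirconium on the terminal carbon and gives the (E)-alkenylzirconocene 15, which ZnCl2 converts into alkenylzinc 16; Pd(0) inserts into the C7–OTf bond of 13 with retention, and transmetalation and reductive elimination then form C6–C7. The closest known reaction type is the Negishi coupling of hydrozirconation-derived alkenyl metals with enol triflates. No ring is closed and no stereocentre is created; C12 is untouched. 5E is fixed by the syn-addition of Zr–H, and 7Z is carried over from 13 with retention, helped by the cis C9 carbonyl, which can chelate palladium in the alkenylpalladium intermediate. The step needs oxidative addition at C–OTf in preference to the C10–Cl bond and no 1,4-addition to the enone, which the far higher reactivity of the vinylogous triflate at 0 °C and the mild alkenylzinc should secure. Mild aqueous acid in the work-up then cleaves the tertiary TMS ether of 17 to give 18.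

Compound list
1 | (Z)-oct-2-en-1-ol | CCCCC/C=C\CO | starting material
2 | (Z)-1-chlorooct-2-ene | CCCCC/C=C\CCl | intermediate
3 | (R)-4-[(tert-butyldimethylsilyl)oxy]cyclopent-2-en-1-one | O=C1C=C[C@H](O[Si](C)(C)C(C)(C)C)C1 | starting material
4 | (Z)-oct-2-en-1-ylbarium chloride | CCCCC/C=C\C[Ba]Cl | intermediate (not isolated)
5 | (1S,4R)-4-[(tert-butyldimethylsilyl)oxy]-1-[(2Z)-oct-2-en-1-yl]cyclopent-2-en-1-ol | CCCCC/C=C\C[C@@]1(O)C=C[C@H](O[Si](C)(C)C(C)(C)C)C1 | intermediate
6 | (1S,4R)-1-[(2Z)-oct-2-en-1-yl]cyclopent-2-ene-1,4-diol | CCCCC/C=C\C[C@@]1(O)C=C[C@H](O)C1 | intermediate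
7 | (4S)-4-hydroxy-4-[(2Z)-oct-2-en-1-yl]cyclopent-2-en-1-one | CCCCC/C=C\C[C@@]1(O)C=CC(=O)C1 | intermediate
8 | (1S,4S,5R)-4-hydroxy-4-[(2Z)-oct-2-en-1-yl]-6-oxabicyclo[3.1.0]hexan-2-one (epoxide cis to OH) | CCCCC/C=C\C[C@@]1(O)[C@@H]2O[C@@H]2C(=O)C1 | intermediate
9 | (4S)-2-chloro-4-hydroxy-4-[(2Z)-oct-2-en-1-yl]cyclopent-2-en-1-one | CCCCC/C=C\C[C@@]1(O)C=C(Cl)C(=O)C1 | intermediate
10 | (4S)-2-chloro-4-[(2Z)-oct-2-en-1-yl]-4-[(trimethylsilyl)oxy]cyclopent-2-en-1-one | CCCCC/C=C\C[C@@]1(O[Si](C)(C)C)C=C(Cl)C(=O)C1 | intermediate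
11 | lithium enolate of 10 (stereocentre unchanged) | CCCCC/C=C\C[C@@]1(O[Si](C)(C)C)C=C(Cl)C([O-])=C1.[Li+] | intermediate (not isolated)
12 | lithium (Z)-enolate of the 5-formyl derivative of 10 (chelated oxidomethylene ketone) | CCCCC/C=C\C[C@@]1(O[Si](C)(C)C)C=C(Cl)C(=O)/C1=C\[O-].[Li+] | intermediate (not isolated)
13 | (Z)-[(2R)-4-chloro-2-[(2Z)-oct-2-en-1-yl]-5-oxo-2-[(trimethylsilyl)oxy]cyclopent-3-en-1-ylidene]methyl trifluoromethanesulfonate | CCCCC/C=C\C[C@@]1(O[Si](C)(C)C)C=C(Cl)C(=O)/C1=C\OS(=O)(=O)C(F)(F)F | intermediate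
14 | methyl hex-5-ynoate | COC(=O)CCCC#C | starting material
15 | chlorobis(cyclopentadienyl)[(1E)-6-methoxy-6-oxohex-1-en-1-yl]zirconium | COC(=O)CCC/C=C/[Zr](Cl)(C1C=CC=C1)C1C=CC=C1 | intermediate (not isolated)
16 | [(1E)-6-methoxy-6-oxohex-1-en-1-yl]zinc chloride | COC(=O)CCC/C=C/[Zn]Cl | intermediate (not isolated)
17 | chlorovulone III 12-O-trimethylsilyl ether | CCCCC/C=C\C[C@@]1(O[Si](C)(C)C)C=C(Cl)C(=O)/C1=C\C=C\CCCC(=O)OC | intermediate (not isolated)
18 | chlorovulone III, methyl (5E,7Z,12R,14Z)-10-chloro-12-hydroxy-9-oxoprosta-5,7,10,14-tetraen-1-oate | CCCCC/C=C\C[C@@]1(O)C=C(Cl)C(=O)/C1=C\C=C\CCCC(=O)OC | target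

Total step count: 9. Longest linear sequence: 9 steps (1 → 2 → 5 → 6 → 7 → 8 → 9 → 10 → 13 → 18).

Steps most likely to fail

Step 8. The enolate may lose the C4 silyloxy group by β-elimination, and the enol triflate may form or equilibrate (addition–elimination) with incomplete Z geometry. The fallback sets out from 10 and avoids a free enolate. Soft enolisation (TMSOTf, Et3N, CH2Cl2, −78 °C) should give the 2-silyloxycyclopentadiene F1. Electrophilic formylation with the Vilsmeier salt (DMF/(COCl)2, 0 °C) and aqueous NaOAc hydrolysis should give the chelated (Z)-5-(hydroxymethylene) ketone F2. Triflation under biphasic lithium-chelate control (Tf2O, saturated aq. LiOH, toluene, 5 °C) comes back to the route at 13.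

Step 9. The alkenylpalladium intermediate may isomerise (Z to E at C7=C8), zirconium hydride may reduce the ester or the enone, and palladium may insert at C–Cl. The fallback sets out from 13 and 14 and builds the 5E alkene by reduction instead of hydrometalation. Sonogashira coupling (PdCl2(PPh3)2, CuI, i-Pr2NH, THF) should give the 5,6-didehydro enynone F3. Ruthenium-catalysed trans-hydrosilylation ([Cp*Ru(MeCN)3]PF6, (EtO)3SiH, CH2Cl2, 0 °C) should give the (Z)-alkenylsilane F4; either regioisomer converges. Protodesilylation (CuI, TBAF, THF), which also removes the TMS ether, comes back at 18.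

Step 2. The allylbarium may equilibrate by 1,3-metal shift (γ-attack or Z to E leakage), facial selectivity may be incomplete, and the ketone may be enolised. The fallback sets out from 3 and installs the Z-alkene by metathesis. Allylmagnesium bromide (THF, −78 °C) should add anti to the silyloxy group to give the allyl carbinol F5. Z-selective cross-metathesis with hept-1-ene (cyclometalated ruthenium Z-selective catalyst, THF, 35 °C) comes back at 5.

Further compounds
F1 | step 8 | silyl dienol ether of 10, {[(3S)-5-chloro-3-[(2Z)-oct-2-en-1-yl]-3-[(trimethylsilyl)oxy]cyclopenta-1,4-dien-1-yl]oxy}trimethylsilane | CCCCC/C=C\C[C@@]1(O[Si](C)(C)C)C=C(Cl)C(O[Si](C)(C)C)=C1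
F2 | step 8 | (Z)-5-(hydroxymethylene) derivative of 10 (chelated enol of the 5-formyl ketone) | CCCCC/C=C\C[C@@]1(O[Si](C)(C)C)C=C(Cl)C(=O)/C1=C\O
F3 | step 9 | 5,6-didehydro analogue of 17 (C5≡C6 enynone) | CCCCC/C=C\C[C@@]1(O[Si](C)(C)C)C=C(Cl)C(=O)/C1=C\C#CCCCC(=O)OC
F4 | step 9 | (5Z)-5-(triethoxysilyl) derivative of 17 (alkenylsilane) | CCCCC/C=C\C[C@@]1(O[Si](C)(C)C)C=C(Cl)C(=O)/C1=C\C=C(/[Si](OCC)(OCC)OCC)\CCCC(=O)OC
F5 | step 2 | (1S,4R)-4-[(tert-butyldimethylsilyl)oxy]-1-(prop-2-en-1-yl)cyclopent-2-en-1-ol | C=CC[C@@]1(O)C=C[C@H](O[Si](C)(C)C(C)(C)C)C1
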